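## Retrosynthetic overview

1. Cleave the C6 ester: an O-acetyl p-coumaric acid plus the bicyclic 4,6-dihydroxy-7-en-9-one core.
2. Read the 6-hydroxy-7-en-9-one as a redox-transposed 9-hydroxy-7-en-6-one (C9 oxidation, then C4-OH-directed C6 reduction). That compound comes from reductive opening of a C5–O–C9 ether bridge next to a C6 ketone.
3. The ether-bridged enone is the intramolecular [5+2] adduct of a 3-oxidopyrylium and a 1,1-disubstituted alkene tethered through the C4 carbinol. The five-membered ring, the seven-membered ring and the ether bridge all form in this one operation; no carbocycle exists before it.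
4. The pyrylium comes from a 4-methyl-2-furyl carbinol by oxidative ring expansion. The furyl diol is built from a lithiated methylfuran and a dioxolanone that carries the quaternary C4 carbinol.
5. C4 is the only stereocentre brought in (alkylation of the pivaldehyde acetal of an enantiopure α-hydroxy acid); C1, C5 and C6 are relayed from it.

Assumption: all bicyclic compounds are numbered as daucanes (C1 = ring-fusion carbon bearing CH3, C2 and C3 = CH2, C4 = carbinol carbon bearing i-Pr, C5 = ring-fusion CH, C6 = ester carbon, C7=C8 with CH3 on C8, C9 = ketone carbon, C10 = CH2); in this numbering the target is 1R,4R,5S,6S.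

## Route

Step 1
Reactants: 1 (R)-2-hydroxy-3-methylbutanoic acid; 2 pivaldehyde (2,2-dimethylpropanal)
Product: 3 (2R,5R)-2-tert-butyl-5-isopropyl-1,3-dioxolan-4-one
Conditions: TsOH·H2O (cat.), H2SO4 (cat.), pentane, reflux, Dean–Stark; recrystallise from pentane at −78 °C
Reagents that add atoms: pivaldehyde, CC(C)(C)C=O
Why: Acid-catalysed acetalisation (Seebach dioxolanone formation) under thermodynamic control gives the cis acetal, so the 5R centre of 1 fixes the new acetal centre as 2R (t-Bu cis to i-Pr), and crystallisation removes the minor trans isomer that would erode the ee later.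

Step 2
Reactants: 3 (2R,5R)-2-tert-butyl-5-isopropyl-1,3-dioxolan-4-one; 4 4-bromo-2-methylbut-1-ene
Product: 6 (2R,5R)-2-tert-butyl-5-isopropyl-5-(3-methylbut-3-en-1-yl)-1,3-dioxolan-4-one, via lithium enolate 5 (not isolated)
Conditions: LiN(i-Pr)2 (LDA, 1.05 equiv), THF, −78 °C; then 4 (2 equiv), HMPA, −78 → −30 °C
Reagents that add atoms: 4-bromo-2-methylbut-1-ene, C=C(C)CCBr
Why: Seebach self-regeneration-of-stereocentres alkylation: deprotonation makes C5 planar in enolate 5 and the bromide is attacked in an SN2 reaction on the face anti to the tert-butyl group of the surviving 2R acetal centre, so the chain takes the place of the former hydrogen and the quaternary carbinol centre is rebuilt as 5R (it becomes C4 of the target).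

Step 3
Reactants: 6 (2R,5R)-2-tert-butyl-5-isopropyl-5-(3-methylbut-3-en-1-yl)-1,3-dioxolan-4-one; 7 3-methylfuran
Product: 10 (1RS,2R)-2-isopropyl-5-methyl-1-(4-methylfuran-2-yl)hex-5-ene-1,2-diol, via furyllithium 8 (not isolated), via hydroxy ketone 9 (not isolated)
Conditions: 7 (1.3 equiv), n-BuLi (1.2 equiv), THF, −78 → 0 °C; then 6, −78 → 0 °C; then MeOH, NaBH4, 0 °C
Reagents that add atoms: 3-methylfuran, Cc1ccoc1 (used as its 2-lithio derivative 8, [Li]c1cc(C)co1)
Why: n-BuLi lithiates 3-methylfuran at the α-position remote from the methyl group to give 8, which undergoes acyl substitution at the dioxolanone carbonyl (the acetal collapses and releases pivaldehyde) to give ketone 9, and NaBH4 then reduces the ketone in the same flask; the quaternary centre is untouched and the new carbinol centre need not be controlled because it becomes sp2 in step 6.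

Step 4
Reactants: 10 (1RS,2R)-2-isopropyl-5-methyl-1-(4-methylfuran-2-yl)hex-5-ene-1,2-diol
Product: 11 6-hydroxy-2-[(3R)-3-hydroxy-2,6-dimethylhept-6-en-3-yl]-5-methyl-2H-pyran-3(6H)-one (mixture at C2 and C6)
Conditions: NBS (1.05 equiv), NaHCO3, THF/H2O 4:1, 0 °C
Reagents that add atoms: water, O
Why: Achmatowicz oxidative ring expansion: the electron-rich furan is brominated in preference to the 1,1-disubstituted alkene, water opens it to the cis-enedione and the secondary carbinol oxygen closes the six-membered hemiacetal, the two new stereocentres being irrelevant because both carbons become sp2 in 13.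

Step 5
Reactants: 11 6-hydroxy-2-[(3R)-3-hydroxy-2,6-dimethylhept-6-en-3-yl]-5-methyl-2H-pyran-3(6H)-one
Product: 12 6-[(3R)-3-hydroxy-2,6-dimethylhept-6-en-3-yl]-3-methyl-5-oxo-5,6-dihydro-2H-pyran-2-yl acetate (mixture of diastereomers)
Conditions: Ac2O (1.5 equiv), pyridine, DMAP (cat.), CH2Cl2, 0 °C
Reagents that add atoms: acetic anhydride, CC(=O)OC(C)=O
Why: DMAP-catalysed acylation converts only the hemiacetal hydroxyl into the acetate leaving group, the hindered tertiary alcohol being inert under these conditions, and no relevant stereocentre is formed.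

Step 6
Reactants: 12 6-[(3R)-3-hydroxy-2,6-dimethylhept-6-en-3-yl]-3-methyl-5-oxo-5,6-dihydro-2H-pyran-2-yl acetate
Product: 14 (1R,4R,5S,9S)-5,9-epoxy-4-hydroxydauc-7-en-6-one, via oxidopyrylium 13 (not isolated)
Conditions: DABCO (2 equiv), MeCN (0.01 M), 60 °C
Reagents that add atoms: none
Why: Amine-induced loss of acetic acid gives the 3-oxidopyrylium 13, which adds across its C2 and C6 termini to the tethered 1,1-disubstituted alkene in an intramolecular oxidopyrylium–alkene [5+2] cycloaddition (Sammes/Wender type) that closes the five-membered ring, the seven-membered ring and the ether bridge at once; the three-atom tether allows only the mode that puts the angular methyl and C6 cis on the new cyclopentane, and the C4 carbinol selects the alkene face by holding its OH in the pyrylium plane hydrogen-bonded to the oxido oxygen with the i-Pr group turned away from the incoming alkene (minimal allylic 1,3-strain), which sets C1 as R with OH and methyl cis, C5 as S and C9 as S.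

Step 7
Reactants: 14 (1R,4R,5S,9S)-5,9-epoxy-4-hydroxydauc-7-en-6-one
Product: 15 (1R,4R,5R,9S)-4,9-dihydroxydauc-7-en-6-one
Conditions: SmI2 (2.5 equiv), THF/MeOH 20:1, −78 °C
Reagents that add atoms: none
Why: Reductive cleavage of an α-alkoxy ketone with SmI2 (ketyl formation, chelation-assisted scission of the strained bridgehead C5–O bond next to the carbonyl, protonation of the samarium enolate by MeOH) opens the ether bridge to the γ-hydroxy enone; C5 is protonated on the face just vacated by oxygen, which gives the trans-fused epimer that is also the thermodynamic one (C6 anti to i-Pr and hydrogen-bonded to the C4 hydroxyl), and C9 keeps its configuration.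

Step 8
Reactants: 15 (1R,4R,5R,9S)-4,9-dihydroxydauc-7-en-6-one
Product: 16 (1R,4R,5R)-4-hydroxydauc-7-ene-6,9-dione
Conditions: Dess–Martin periodinane (1.3 equiv), pyridine, CH2Cl2, 0 °C → rt
Reagents that add atoms: none
Why: Dess–Martin oxidation turns the secondary allylic C9 alcohol into the ketone while the tertiary alcohol cannot react, so the C9 stereocentre is erased and the cyclohept-2-ene-1,4-dione is obtained with C5 (now epimerisable) resting in its preferred trans-fused form.

Step 9
Reactants: 16 (1R,4R,5R)-4-hydroxydauc-7-ene-6,9-dione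
Product: 17 (1R,4R,5S,6S)-4,6-dihydroxydauc-7-en-9-one
Conditions: Me4NBH(OAc)3 (5 equiv), MeCN/AcOH 1:1, −30 °C
Reagents that add atoms: none
Why: Saksena–Evans hydroxyl-directed reduction: the C4 hydroxyl exchanges onto boron and delivers hydride through a six-membered chair to the C6 carbonyl only (the C9 carbonyl has no hydroxyl within reach and triacetoxyborohydride alone does not reduce ketones at −30 °C), from the face syn to the C4 oxygen, which gives the 6α (6S) alcohol with its hydroxyl anti to the angular methyl and locks C5 (descriptor now S, geometry unchanged).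

Step 10
Reactants: 17 (1R,4R,5S,6S)-4,6-dihydroxydauc-7-en-9-one; 18 (E)-3-(4-acetoxyphenyl)prop-2-enoic acid
Product: 19 (1R,4R,5S,6S)-4-hydroxy-9-oxodauc-7-en-6-yl (E)-3-(4-acetoxyphenyl)prop-2-enoate
Conditions: 18 (1.5 equiv), DIC (1.6 equiv), DMAP (0.5 equiv), CH2Cl2, 0 °C → rt
Reagents that add atoms: (E)-3-(4-acetoxyphenyl)prop-2-enoic acid, CC(=O)Oc1ccc(/C=C/C(=O)O)cc1
Why: Steglich esterification (carbodiimide activation, DMAP acyl transfer) acylates the secondary allylic C6 hydroxyl with retention while the tertiary C4 hydroxyl is too hindered to react, and the E alkene of the cinnamate is carried over unchanged.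

Step 11
Reactants: 19 (1R,4R,5S,6S)-4-hydroxy-9-oxodauc-7-en-6-yl (E)-3-(4-acetoxyphenyl)prop-2-enoate
Product: 20 (1R,4R,5S,6S)-4-hydroxy-9-oxodauc-7-en-6-yl (E)-3-(4-hydroxyphenyl)prop-2-enoate (CNP0310968.1)
Conditions: NH4OAc, MeOH, rt
Reagents that add atoms: none
Why: Chemoselective methanolysis of the aryl acetate (transesterification; phenoxide is a far better leaving group than the hindered secondary alkoxide of the cinnamate) frees the phenol under near-neutral conditions without touching the enone, the cinnamate or any stereocentre.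

## Compound list

1 | (R)-2-hydroxy-3-methylbutanoic acid (commercial; diazotisation product of D-valine) | CC(C)[C@@H](O)C(=O)O | starting material
2 | pivaldehyde (2,2-dimethylpropanal) | CC(C)(C)C=O | starting material
3 | (2R,5R)-2-tert-butyl-5-isopropyl-1,3-dioxolan-4-one (cis) | CC(C)[C@H]1O[C@@H](C(C)(C)C)OC1=O | intermediate
4 | 4-bromo-2-methylbut-1-ene | C=C(C)CCBr | starting material
5 | lithium (2R)-2-tert-butyl-5-isopropyl-1,3-dioxol-4-olate (lithium enolate of 3) | CC(C)C1=C([O-])O[C@H](C(C)(C)C)O1.[Li+] | intermediate (not isolated)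
6 | (2R,5R)-2-tert-butyl-5-isopropyl-5-(3-methylbut-3-en-1-yl)-1,3-dioxolan-4-one | CC(C)[C@@]1(CCC(C)=C)O[C@@H](C(C)(C)C)OC1=O | intermediate
7 | 3-methylfuran | Cc1ccoc1 | starting material
8 | (4-methylfuran-2-yl)lithium | [Li]c1cc(C)co1 | intermediate (not isolated)
9 | (2R)-2-hydroxy-2-isopropyl-5-methyl-1-(4-methylfuran-2-yl)hex-5-en-1-one | CC(C)[C@](O)(CCC(C)=C)C(=O)c1cc(C)co1 | intermediate (not isolated)
10 | (1RS,2R)-2-isopropyl-5-methyl-1-(4-methylfuran-2-yl)hex-5-ene-1,2-diol | CC(C)[C@](O)(CCC(C)=C)C(O)c1cc(C)co1 | intermediate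
11 | 6-hydroxy-2-[(3R)-3-hydroxy-2,6-dimethylhept-6-en-3-yl]-5-methyl-2H-pyran-3(6H)-one | CC(C)[C@](O)(CCC(C)=C)C1OC(O)C(C)=CC1=O | intermediate
12 | 6-[(3R)-3-hydroxy-2,6-dimethylhept-6-en-3-yl]-3-methyl-5-oxo-5,6-dihydro-2H-pyran-2-yl acetate | CC(C)[C@](O)(CCC(C)=C)C1OC(OC(C)=O)C(C)=CC1=O | intermediate
13 | 2-[(3R)-3-hydroxy-2,6-dimethylhept-6-en-3-yl]-5-methylpyrylium-3-olate | CC(C)[C@](O)(CCC(C)=C)c1[o+]cc(C)cc1[O-] | intermediate (not isolated)
14 | (1R,4R,5S,9S)-5,9-epoxy-4-hydroxydauc-7-en-6-one (ether bridge from ring-fusion C5 to C9; C6 ketone conjugated with C7=C8; 4-OH and 1-CH3 cis) | CC1=CC(=O)[C@]23O[C@H]1C[C@@]2(C)CC[C@@]3(O)C(C)C | intermediate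
15 | (1R,4R,5R,9S)-4,9-dihydroxydauc-7-en-6-one (trans-fused; 5-H and 9-OH on the face opposite to 1-CH3 and 4-OH) | CC1=CC(=O)[C@@H]2[C@](C)(CC[C@@]2(O)C(C)C)C[C@@H]1O | intermediate
16 | (1R,4R,5R)-4-hydroxydauc-7-ene-6,9-dione | CC1=CC(=O)[C@@H]2[C@](C)(CC[C@@]2(O)C(C)C)CC1=O | intermediate
17 | (1R,4R,5S,6S)-4,6-dihydroxydauc-7-en-9-one | CC1=C[C@H](O)[C@@H]2[C@](C)(CC[C@@]2(O)C(C)C)CC1=O | intermediate
18 | (E)-3-(4-acetoxyphenyl)prop-2-enoic acid (4-acetoxycinnamic acid) | CC(=O)Oc1ccc(/C=C/C(=O)O)cc1 | starting material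
19 | (1R,4R,5S,6S)-4-hydroxy-9-oxodauc-7-en-6-yl (E)-3-(4-acetoxyphenyl)prop-2-enoate | CC1=C[C@H](OC(=O)/C=C/c2ccc(OC(C)=O)cc2)[C@@H]2[C@](C)(CC[C@@]2(O)C(C)C)CC1=O | intermediate
20 | (1R,4R,5S,6S)-4-hydroxy-9-oxodauc-7-en-6-yl (E)-3-(4-hydroxyphenyl)prop-2-enoate = (3R,3aS,4S,8aR)-3-hydroxy-3-isopropyl-6,8a-dimethyl-7-oxo-1,2,3,3a,4,7,8,8a-octahydroazulen-4-yl (E)-3-(4-hydroxyphenyl)acrylate | CC1=C[C@H](OC(=O)/C=C/c2ccc(O)cc2)[C@@H]2[C@](C)(CC[C@@]2(O)C(C)C)CC1=O | target

## Step count and risks

Total steps: 11. Longest linear sequence: 11 (1 → 20; compounds 2, 4, 7 and 18 are bought). The ee of 20 rests on the diastereomeric purity of 3.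

Steps most likely to fail, with fallbacks:

- **Step 6 (the cycloaddition).** Two fully substituted carbons are joined next to a third. The free tertiary hydroxyl could also divert the acetate or the pyrylium (bicyclic ketal formation, retro-aldol), and 13 can dimerise. The fallback sets out from 12 and comes back at 14. The tertiary hydroxyl is silylated with N-(trimethylsilyl)imidazole in CH2Cl2 to give 6-[(3R)-2,6-dimethyl-3-(trimethylsilyloxy)hept-6-en-3-yl]-3-methyl-5-oxo-5,6-dihydro-2H-pyran-2-yl acetate F2. Under the same DABCO/MeCN conditions, where the face is now chosen by allylic strain alone and no hydroxyl can interfere, this gives (1R,4R,5S,9S)-5,9-epoxy-4-(trimethylsilyloxy)dauc-7-en-6-one F3. Citric acid in MeOH removes the silyl group to give 14.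

- **Step 7 (SmI2 opening).** The bridging oxygen is α to the ketone on one side and vinylogously γ on the other, so cleavage of the C9–O bond could compete. Protonation could also give the cis-fused C5 epimer. The fallback sets out from 14 and comes back at 16. Hydrogenation (H2, Pd/C, EtOAc, from the face of the ether bridge) removes the conjugation and gives (1R,4R,5S,8S,9S)-5,9-epoxy-4-hydroxydaucan-6-one F4. SmI2 in THF/MeOH can then only break the C5–O bond and gives (1R,4R,5R,8S,9S)-4,9-dihydroxydaucan-6-one F5. Dess–Martin oxidation gives the 1,4-diketone (1R,4R,5R,8S)-4-hydroxydaucane-6,9-dione F6. Dehydrogenation between the two carbonyls with SeO2 in t-BuOH at 80 °C gives 16.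

- **Step 2 (alkylation).** A hindered, thermally fragile enolate meets an unactivated homoallylic bromide that can undergo E2 elimination to isoprene. The fallback sets out from 3 and comes back at 6. The lithium enolate of 3 (LiN(i-Pr)2, THF, −78 °C) is added in a Michael reaction to but-3-en-2-one to give (2R,5R)-2-tert-butyl-5-isopropyl-5-(3-oxobutyl)-1,3-dioxolan-4-one F1, with the same facial control. Wittig methylenation of the ketone (Ph3P=CH2, THF, 0 °C; the lactone carbonyl does not react) gives 6.

Further compounds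

F1 | step 2 | (2R,5R)-2-tert-butyl-5-isopropyl-5-(3-oxobutyl)-1,3-dioxolan-4-one | CC(C)[C@@]1(CCC(C)=O)O[C@@H](C(C)(C)C)OC1=O
F2 | step 6 | 6-[(3R)-2,6-dimethyl-3-(trimethylsilyloxy)hept-6-en-3-yl]-3-methyl-5-oxo-5,6-dihydro-2H-pyran-2-yl acetate | CC(C)[C@](O[Si](C)(C)C)(CCC(C)=C)C1OC(OC(C)=O)C(C)=CC1=O
F3 | step 6 | (1R,4R,5S,9S)-5,9-epoxy-4-(trimethylsilyloxy)dauc-7-en-6-one | CC1=CC(=O)[C@]23O[C@H]1C[C@@]2(C)CC[C@@]3(O[Si](C)(C)C)C(C)C
F4 | step 7 | (1R,4R,5S,8S,9S)-5,9-epoxy-4-hydroxydaucan-6-one | C[C@H]1CC(=O)[C@]23O[C@H]1C[C@@]2(C)CC[C@@]3(O)C(C)C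
F5 | step 7 | (1R,4R,5R,8S,9S)-4,9-dihydroxydaucan-6-one | C[C@H]1CC(=O)[C@@H]2[C@](C)(CC[C@@]2(O)C(C)C)C[C@@H]1O
F6 | step 7 | (1R,4R,5R,8S)-4-hydroxydaucane-6,9-dione | C[C@H]1CC(=O)[C@@H]2[C@](C)(CC[C@@]2(O)C(C)C)CC1=O
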